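**Plan**
- Retrosynthesis: after removal of the 4'-O-allyl and O-silyl groups, the C4a–C5 bond of the flavone is cut. This opens ring A, the 5,7-dihydroxybenzo ring fused to the pyranone at C4a–C8a: a phloroglucinol with acetate-type 1,3-oxygenation, so it can be written as a CH2–CO–CH2–CO2Me chain on a 2-aryl-4-pyranone.
- That chain is cut at CH2–CO2Me (carboxylation) and at pyranyl-CH2–COCH3 (acylation). The pyranone ring O–C bond is opened to a 1-aryl-1,3,5-triketone, which is cut into the B-ring methyl benzoate and acetylacetone.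
- Forward order: B ring with its finished side chain, then ring C (pyranone) by cyclodehydration, then the four-carbon keto ester chain, then ring A by Claisen closure, then deprotection.
- Stereochemistry: the single (R) carbinol centre comes from a Shi epoxidation of a prenyl group. The epoxide is isomerised to the allylic alcohol without breaking the C–O bond at that carbon, and no later step touches it.

Key step: step 10

Assumption: the D-fructose-derived Shi ketone is taken to give the (R)-epoxide from the ArCH2CH=CMe2 unit, by analogy with its known sense of induction on trans-disubstituted and trisubstituted alkenes; if the sense were opposite, the enantiomeric ketone would be used.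

Abbreviation: Ar = 3-[(2R)-2-(tert-butyldimethylsilyloxy)-3-methylbut-3-en-1-yl]-4-(prop-2-en-1-yloxy)phenyl.

**Route**

Step 1
Reactants: 1 methyl 4-hydroxybenzoate; 2 prenyl bromide (1-bromo-3-methylbut-2-ene)
Product: 3 methyl 4-hydroxy-3-(3-methylbut-2-en-1-yl)benzoate
Conditions: NaH (1.0 equiv), toluene, 0 °C → rt; then 2, rt → 50 °C
Reagents that add atoms: none
Why: ortho C-alkylation of a sodium phenoxide by an allylic halide in a non-polar solvent, where the tight ion pair directs the electrophile to the ring carbon next to oxygen and the para position is blocked by the ester.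

Step 2
Reactants: 3 methyl 4-hydroxy-3-(3-methylbut-2-en-1-yl)benzoate
Product: 4 methyl 3-(3-methylbut-2-en-1-yl)-4-(prop-2-en-1-yloxy)benzoate
Conditions: allyl bromide, K2CO3, acetone, reflux
Reagents that add atoms: allyl bromide, C=CCBr
Why: Williamson etherification of the phenol, which masks it with a group that can later be removed by Pd(0) without acid.

Step 3
Reactants: 4 methyl 3-(3-methylbut-2-en-1-yl)-4-(prop-2-en-1-yloxy)benzoate
Product: 5 methyl 3-{[(2R)-3,3-dimethyloxiran-2-yl]methyl}-4-(prop-2-en-1-yloxy)benzoate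
Conditions: D-fructose-derived Shi ketone (0.3 equiv), Oxone, K2CO3, Bu4NHSO4, Na2B4O7/Na2EDTA buffer, MeCN–DMM–H2O, 0 °C
Reagents that add atoms: Oxone (potassium peroxymonosulfate), [K+].[O-]S(=O)(=O)OO
Why: Shi asymmetric epoxidation, in which the chiral dioxirane delivers oxygen to the electron-rich trisubstituted prenyl alkene through a spiro transition state and so sets the (R) centre, while the monosubstituted allyl ether alkene is too unreactive to compete.

Step 4
Reactants: 5 methyl 3-{[(2R)-3,3-dimethyloxiran-2-yl]methyl}-4-(prop-2-en-1-yloxy)benzoate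
Product: 6 methyl 3-[(2R)-2-hydroxy-3-methylbut-3-en-1-yl]-4-(prop-2-en-1-yloxy)benzoate
Conditions: Et2Al(TMP) (4 equiv, from Et2AlCl and LiTMP), toluene, 0 °C; Rochelle salt work-up
Reagents that add atoms: none
Why: aluminium amide-mediated isomerisation of a trisubstituted epoxide to an allylic alcohol, in which aluminium binds the oxygen, the tertiary C–O bond breaks and a methyl proton is removed in a syn β-elimination, so the secondary C–O bond and the (R) configuration are kept.

Step 5
Reactants: 6 methyl 3-[(2R)-2-hydroxy-3-methylbut-3-en-1-yl]-4-(prop-2-en-1-yloxy)benzoate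
Product: 7 methyl 3-[(2R)-2-(tert-butyldimethylsilyloxy)-3-methylbut-3-en-1-yl]-4-(prop-2-en-1-yloxy)benzoate (Ar–CO2Me)
Conditions: TBSCl, imidazole, DMAP (cat.), DMF, rt
Reagents that add atoms: tert-butyldimethylsilyl chloride, CC(C)(C)[Si](C)(C)Cl
Why: standard imidazole-promoted silylation of a secondary alcohol, giving an ether that withstands the strong bases of the following steps.

Step 6
Reactants: 7 Ar–CO2Me; 8 acetylacetone (pentane-2,4-dione)
Product: 9 1-Ar-hexane-1,3,5-trione
Conditions: 8 (3 equiv), LDA (6 equiv), THF, −78 → 0 °C; then 7, 0 °C → rt; aq. NH4Cl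
Reagents that add atoms: none
Why: terminal acylation of a β-diketone dianion (Claisen condensation), in which the more basic terminal carbanion attacks the aryl ester and excess dianion absorbs the acidic proton of the triketone formed.

Step 7
Reactants: 9 1-Ar-hexane-1,3,5-trione
Product: 10 2-Ar-6-methyl-4H-pyran-4-one
Conditions: PPh3, CCl4, Et3N, THF, rt
Reagents that add atoms: none
Why: Appel-type cyclodehydration of a 1,3,5-triketone to a γ-pyrone (enol oxyphosphonium, attack by the second enol oxygen, loss of Ph3PO), chosen because it is non-acidic and spares the allylic silyl ether and the isopropenyl group.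

Step 8
Reactants: 10 2-Ar-6-methyl-4H-pyran-4-one; 11 N-methoxy-N-methylacetamide
Product: 12 2-Ar-6-(2-oxopropyl)-4H-pyran-4-one
Conditions: LiHMDS (1.2 equiv), THF, −78 °C; then 11, −78 → −20 °C; aq. NH4Cl
Reagents that add atoms: none
Why: lateral (vinylogous) deprotonation of the 6-methyl group of the γ-pyrone followed by C-acylation with a Weinreb amide, whose chelated tetrahedral intermediate prevents over-addition and keeps the acidic product masked until work-up.

Step 9
Reactants: 12 2-Ar-6-(2-oxopropyl)-4H-pyran-4-one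
Product: 14 methyl 4-(6-Ar-4-oxo-4H-pyran-2-yl)-3-oxobutanoate, via keto acid 13 (not isolated)
Conditions: LDA (2.3 equiv), THF, −78 → −20 °C; CO2 (g), −78 °C; cold 0.5 M HCl to pH 3; then TMSCHN2, MeOH–toluene, 0 °C
Reagents that add atoms: carbon dioxide, O=C=O; (trimethylsilyl)diazomethane, C[Si](C)(C)C=[N+]=[N-]
Why: dianion carboxylation of a 1,3-dicarbonyl-type enolate, in which the second deprotonation takes place at the terminal methyl group and that carbanion captures CO2 to give a carboxylate too weakly acidic to quench remaining dianion, followed by cold esterification before the β-keto acid can lose CO2.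

Step 10
Reactants: 14 methyl 4-(6-Ar-4-oxo-4H-pyran-2-yl)-3-oxobutanoate
Product: 16 2-Ar-5,7-dihydroxy-4H-chromen-4-one, via trione tautomer 15 (not isolated)
Conditions: Mg(OMe)2 (5 equiv), MeOH, 0.01 M, reflux; aq. NH4Cl
Reagents that add atoms: none
Why: Proposed new method: in methanol the magnesium enolates of 14 equilibrate, and the tautomer deprotonated at the CH2 between pyranone and ketone is a vinylogous enolate whose charge reaches the ring CH next to the chain-bearing carbon (pyranone C3, α to the ring carbonyl); this carbon adds to the magnesium-bound ester carbonyl, methoxide leaves, and trione 15 enolises at once to the 5,7-dihydroxybenzo ring, which makes the closure irreversible. The closest known reaction types are the magnesium methoxide Claisen cyclisation of 3,5,7-triketo esters to acylphloroglucinols and the C-acylation and aldol chemistry of side-chain anions of 4-pyranones. Ring A closes in a 6-(enolexo)-exo-trig mode, and no stereocentre is formed. The step needs C-acylation at pyranone C3 in preference to aldol closure, lactonisation and intermolecular condensation: aldol attack of the ester α-carbon on the pyranone carbonyl would give a bridged ring and meets a weakly electrophilic vinylogous-ester carbonyl, the oxygen that would otherwise lactonise to a 2-pyranone is locked as the pyranone ring oxygen, and high dilution suppresses intermolecular reaction. The alkyl silyl ether, the aryl allyl ether and both alkenes are inert to magnesium methoxide.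

Step 11
Reactants: 16 2-Ar-5,7-dihydroxy-4H-chromen-4-one
Product: 17 2-{3-[(2R)-2-(tert-butyldimethylsilyloxy)-3-methylbut-3-en-1-yl]-4-hydroxyphenyl}-5,7-dihydroxy-4H-chromen-4-one
Conditions: Pd(PPh3)4 (5 mol%), morpholine (10 equiv), THF, rt
Reagents that add atoms: none
Why: Tsuji–Trost deallylation, in which Pd(0) ionises only the aryl allyl ether (phenoxide leaving group) and excess morpholine traps the π-allyl fragment before the electron-rich ring A can, while the silyl-protected allylic alcohol is not ionised.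

Step 12
Reactants: 17 2-{3-[(2R)-2-(tert-butyldimethylsilyloxy)-3-methylbut-3-en-1-yl]-4-hydroxyphenyl}-5,7-dihydroxy-4H-chromen-4-one
Product: 18 5,7-dihydroxy-2-{4-hydroxy-3-[(2R)-2-hydroxy-3-methylbut-3-en-1-yl]phenyl}-4H-chromen-4-one (target)
Conditions: TBAF, AcOH (1:1), THF, 0 °C → rt
Reagents that add atoms: none
Why: fluoride-induced cleavage of the silyl ether under buffered, non-acidic conditions, so the free ortho-phenol cannot add to the isopropenyl group and the carbinol centre is untouched.

**Compound list**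
1 | methyl 4-hydroxybenzoate | COC(=O)c1ccc(O)cc1 | starting material
2 | prenyl bromide (1-bromo-3-methylbut-2-ene) | CC(C)=CCBr | starting material
3 | methyl 4-hydroxy-3-(3-methylbut-2-en-1-yl)benzoate | COC(=O)c1ccc(O)c(CC=C(C)C)c1 | intermediate
4 | methyl 3-(3-methylbut-2-en-1-yl)-4-(prop-2-en-1-yloxy)benzoate | COC(=O)c1ccc(OCC=C)c(CC=C(C)C)c1 | intermediate
5 | methyl 3-{[(2R)-3,3-dimethyloxiran-2-yl]methyl}-4-(prop-2-en-1-yloxy)benzoate | COC(=O)c1ccc(OCC=C)c(C[C@H]2OC2(C)C)c1 | intermediate
6 | methyl 3-[(2R)-2-hydroxy-3-methylbut-3-en-1-yl]-4-(prop-2-en-1-yloxy)benzoate | COC(=O)c1ccc(OCC=C)c(C[C@@H](O)C(C)=C)c1 | intermediate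
7 | methyl 3-[(2R)-2-(tert-butyldimethylsilyloxy)-3-methylbut-3-en-1-yl]-4-(prop-2-en-1-yloxy)benzoate | COC(=O)c1ccc(OCC=C)c(C[C@@H](O[Si](C)(C)C(C)(C)C)C(C)=C)c1 | intermediate
8 | acetylacetone (pentane-2,4-dione) | CC(=O)CC(C)=O | starting material
9 | 1-{3-[(2R)-2-(tert-butyldimethylsilyloxy)-3-methylbut-3-en-1-yl]-4-(prop-2-en-1-yloxy)phenyl}hexane-1,3,5-trione | CC(=O)CC(=O)CC(=O)c1ccc(OCC=C)c(C[C@@H](O[Si](C)(C)C(C)(C)C)C(C)=C)c1 | intermediate
10 | 2-{3-[(2R)-2-(tert-butyldimethylsilyloxy)-3-methylbut-3-en-1-yl]-4-(prop-2-en-1-yloxy)phenyl}-6-methyl-4H-pyran-4-one | Cc1cc(=O)cc(-c2ccc(OCC=C)c(C[C@@H](O[Si](C)(C)C(C)(C)C)C(C)=C)c2)o1 | intermediate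
11 | N-methoxy-N-methylacetamide | CC(=O)N(C)OC | starting material
12 | 2-{3-[(2R)-2-(tert-butyldimethylsilyloxy)-3-methylbut-3-en-1-yl]-4-(prop-2-en-1-yloxy)phenyl}-6-(2-oxopropyl)-4H-pyran-4-one | CC(=O)Cc1cc(=O)cc(-c2ccc(OCC=C)c(C[C@@H](O[Si](C)(C)C(C)(C)C)C(C)=C)c2)o1 | intermediate
13 | 4-(6-{3-[(2R)-2-(tert-butyldimethylsilyloxy)-3-methylbut-3-en-1-yl]-4-(prop-2-en-1-yloxy)phenyl}-4-oxo-4H-pyran-2-yl)-3-oxobutanoic acid | OC(=O)CC(=O)Cc1cc(=O)cc(-c2ccc(OCC=C)c(C[C@@H](O[Si](C)(C)C(C)(C)C)C(C)=C)c2)o1 | intermediate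
14 | methyl 4-(6-{3-[(2R)-2-(tert-butyldimethylsilyloxy)-3-methylbut-3-en-1-yl]-4-(prop-2-en-1-yloxy)phenyl}-4-oxo-4H-pyran-2-yl)-3-oxobutanoate | COC(=O)CC(=O)Cc1cc(=O)cc(-c2ccc(OCC=C)c(C[C@@H](O[Si](C)(C)C(C)(C)C)C(C)=C)c2)o1 | intermediate
15 | 2-{3-[(2R)-2-(tert-butyldimethylsilyloxy)-3-methylbut-3-en-1-yl]-4-(prop-2-en-1-yloxy)phenyl}-6H-chromene-4,5,7(8H)-trione | O=C1CC(=O)c2c(C1)oc(-c1ccc(OCC=C)c(C[C@@H](O[Si](C)(C)C(C)(C)C)C(C)=C)c1)cc2=O | intermediate
16 | 2-{3-[(2R)-2-(tert-butyldimethylsilyloxy)-3-methylbut-3-en-1-yl]-4-(prop-2-en-1-yloxy)phenyl}-5,7-dihydroxy-4H-chromen-4-one | C=CCOc1ccc(-c2cc(=O)c3c(O)cc(O)cc3o2)cc1C[C@@H](O[Si](C)(C)C(C)(C)C)C(C)=C | intermediate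
17 | 2-{3-[(2R)-2-(tert-butyldimethylsilyloxy)-3-methylbut-3-en-1-yl]-4-hydroxyphenyl}-5,7-dihydroxy-4H-chromen-4-one | Oc1ccc(-c2cc(=O)c3c(O)cc(O)cc3o2)cc1C[C@@H](O[Si](C)(C)C(C)(C)C)C(C)=C | intermediate
18 | 5,7-dihydroxy-2-{4-hydroxy-3-[(2R)-2-hydroxy-3-methylbut-3-en-1-yl]phenyl}-4H-chromen-4-one | C=C(C)[C@H](O)Cc1cc(-c2cc(=O)c3c(O)cc(O)cc3o2)ccc1O | target

**Totals**
Total step count: 12. Longest linear sequence: 12 steps (1 → 18).

**Steps most likely to fail**

1. Step 10 (new method). The closure may lose to opening of the pyranone ring by methoxide, or the β-keto ester may stay as its unreactive chelated enolate so that no C–C bond forms. The fallback uses known chemistry and brings ring A in ready-made, setting out from 7 and rejoining at 16. Ester 7 would be saponified (LiOH, THF–MeOH–H2O) to 3-[(2R)-2-(tert-butyldimethylsilyloxy)-3-methylbut-3-en-1-yl]-4-(prop-2-en-1-yloxy)benzoic acid F1. This would be converted under neutral conditions (1-chloro-N,N,2-trimethylprop-1-en-1-amine, CH2Cl2, 0 °C) into the corresponding benzoyl chloride F2. F2 would then be added to the lithium polyanion of commercial 2',4',6'-trihydroxyacetophenone (LiHMDS, THF, −78 → −10 °C), a one-pot variant of the Baker–Venkataraman route that acylates the ketone enolate on carbon, to give 1-Ar-3-(2,4,6-trihydroxyphenyl)propane-1,3-dione F3. Cyclodehydration of F3 in acetic acid buffered with sodium acetate at 80 °C, conditions chosen to spare the allylic silyl ether, should give flavone 16, from which steps 11 and 12 follow unchanged.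

2. Step 4. The aluminium amide may attack the methyl ester, or it may remove a benzylic proton instead of a methyl proton, which would lead to the conjugated tertiary alcohol. The fallback replaces base-induced isomerisation by hydration and dehydration, setting out from 5 and rejoining at 7 (step 5 is then not needed). Epoxide 5 would be opened by water under mild acid catalysis (cat. HClO4, THF–H2O, 0 °C), with attack at the tertiary carbon so that the stereocentre keeps its C–O bond, giving methyl 3-[(2R)-2,3-dihydroxy-3-methylbutyl]-4-(prop-2-en-1-yloxy)benzoate F4. The secondary hydroxyl would be silylated selectively (TBSCl, imidazole, DMF) to methyl 3-[(2R)-2-(tert-butyldimethylsilyloxy)-3-hydroxy-3-methylbutyl]-4-(prop-2-en-1-yloxy)benzoate F5. Dehydration of the tertiary alcohol towards a methyl group (SOCl2, pyridine, 0 °C) should then give 7.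

3. Step 9. The second deprotonation may not occur cleanly at the terminal methyl group, and the β-keto acid may lose CO2 before it is esterified. The fallback delivers the last two carbons from a malonate half ester, setting out from 10 and rejoining at 14 (compounds 12 and 13 are by-passed). The lateral anion of 10 (LiHMDS, THF, −78 °C) would be quenched with CO2 to give (6-Ar-4-oxo-4H-pyran-2-yl)acetic acid F6. Activation with carbonyldiimidazole (THF, rt) would give the acyl imidazolide 2-Ar-6-[2-(1H-imidazol-1-yl)-2-oxoethyl]-4H-pyran-4-one F7. F7 would be condensed with the magnesium salt of monomethyl malonate (potassium methyl malonate, MgCl2, Et3N, THF, rt) in a decarboxylative Claisen condensation. The acylmalonate half ester 2-(methoxycarbonyl)-4-(6-Ar-4-oxo-4H-pyran-2-yl)-3-oxobutanoic acid F8 loses CO2 on mildly acidic work-up to give 14.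

**Further compounds**
F1 | step 10 | 3-[(2R)-2-(tert-butyldimethylsilyloxy)-3-methylbut-3-en-1-yl]-4-(prop-2-en-1-yloxy)benzoic acid | OC(=O)c1ccc(OCC=C)c(C[C@@H](O[Si](C)(C)C(C)(C)C)C(C)=C)c1
F2 | step 10 | 3-[(2R)-2-(tert-butyldimethylsilyloxy)-3-methylbut-3-en-1-yl]-4-(prop-2-en-1-yloxy)benzoyl chloride | ClC(=O)c1ccc(OCC=C)c(C[C@@H](O[Si](C)(C)C(C)(C)C)C(C)=C)c1
F3 | step 10 | 1-{3-[(2R)-2-(tert-butyldimethylsilyloxy)-3-methylbut-3-en-1-yl]-4-(prop-2-en-1-yloxy)phenyl}-3-(2,4,6-trihydroxyphenyl)propane-1,3-dione | O=C(CC(=O)c1c(O)cc(O)cc1O)c1ccc(OCC=C)c(C[C@@H](O[Si](C)(C)C(C)(C)C)C(C)=C)c1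
F4 | step 4 | methyl 3-[(2R)-2,3-dihydroxy-3-methylbutyl]-4-(prop-2-en-1-yloxy)benzoate | COC(=O)c1ccc(OCC=C)c(C[C@@H](O)C(C)(C)O)c1
F5 | step 4 | methyl 3-[(2R)-2-(tert-butyldimethylsilyloxy)-3-hydroxy-3-methylbutyl]-4-(prop-2-en-1-yloxy)benzoate | COC(=O)c1ccc(OCC=C)c(C[C@@H](O[Si](C)(C)C(C)(C)C)C(C)(C)O)c1
F6 | step 9 | (6-{3-[(2R)-2-(tert-butyldimethylsilyloxy)-3-methylbut-3-en-1-yl]-4-(prop-2-en-1-yloxy)phenyl}-4-oxo-4H-pyran-2-yl)acetic acid | OC(=O)Cc1cc(=O)cc(-c2ccc(OCC=C)c(C[C@@H](O[Si](C)(C)C(C)(C)C)C(C)=C)c2)o1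
F7 | step 9 | 2-{3-[(2R)-2-(tert-butyldimethylsilyloxy)-3-methylbut-3-en-1-yl]-4-(prop-2-en-1-yloxy)phenyl}-6-[2-(1H-imidazol-1-yl)-2-oxoethyl]-4H-pyran-4-one | O=C(Cc1cc(=O)cc(-c2ccc(OCC=C)c(C[C@@H](O[Si](C)(C)C(C)(C)C)C(C)=C)c2)o1)n1ccnc1
F8 | step 9 | 2-(methoxycarbonyl)-4-(6-{3-[(2R)-2-(tert-butyldimethylsilyloxy)-3-methylbut-3-en-1-yl]-4-(prop-2-en-1-yloxy)phenyl}-4-oxo-4H-pyran-2-yl)-3-oxobutanoic acid | COC(=O)C(C(O)=O)C(=O)Cc1cc(=O)cc(-c2ccc(OCC=C)c(C[C@@H](O[Si](C)(C)C(C)(C)C)C(C)=C)c2)o1
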